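## Retrosynthetic overview

1. Target 22 ⇐ hydroxy enal 21 + Meldrum's acid (malonate half-ester). 21 ⇐ bicyclic methyl ester / Weinreb amide 20 by one hydride reduction.
2. 14-Membered ring ⇐ intramolecular HWE closing C-7=C-8 of aldehyde phosphonate 19. Its chain ⇐ Z-selective Julia–Kocienski olefination (C-11=C-12) of methyl ketone 11 with sulfone 17.
3. C-5–C-6 bond and C-4 stereocentre ⇐ light-driven, Mg-chelate-controlled radical addition / hydrogen transfer of iodo acetal 10 to oxolanyl acrylate 9.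
4. 9 ⇐ Knoevenagel / oxa-Michael (sets C-3 cis to the C-1 chain) and Mannich methylenation of lactol 3 ⇐ ozonolysis of (R)-α-terpineol 1 (source of C-1).
5. Ring order: oxolane first (step 2), 14-membered carbocycle second (step 10).

Assumption: compounds 1, 4, 7, 10, 12, 13 and 15 are bought. Atom labels C-1 to C-20 follow cembrane numbering of the target: C-1 is the bridgehead carrying the CMe2–O carbon, C-3 the O-bearing bridgehead, C-4 the CH carrying C-18H2O, C-7=C-8 the enal alkene (C-19 = CHO), C-11=C-12 the methyl-bearing alkene.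

## Route

Step 1
Reactants: 1 (R)-(+)-α-terpineol, 2-[(1R)-4-methylcyclohex-3-en-1-yl]propan-2-ol
Product: 3 (4R)-5,5-dimethyl-4-(3-oxobutyl)oxolan-2-ol (lactol as anomer mixture), via hydroxy keto aldehyde 2 (not isolated)
Conditions: O3, CH2Cl2, −78 °C; then Me2S, −78 °C → rt
Reagents that add atoms: ozone, O=[O+][O-]
Why: Ozonolysis with reductive work-up cleaves the only alkene, and the freed aldehyde is trapped at once by the tertiary alcohol as the five-membered lactol, leaving the terpineol stereocentre (C-1) untouched.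

Step 2
Reactants: 3 (4R)-5,5-dimethyl-4-(3-oxobutyl)oxolan-2-ol; 4 Meldrum's acid (2,2-dimethyl-1,3-dioxane-4,6-dione)
Product: 6 5-[(2R,4R)-5,5-dimethyl-4-(3-oxobutyl)oxolan-2-yl]-2,2-dimethyl-1,3-dioxane-4,6-dione, via alkylidene Meldrum's acid 5 (not isolated)
Conditions: 4 (1.1 equiv), piperidine (10 mol %), AcOH (10 mol %), MeCN, rt, 24 h
Reagents that add atoms: none
Why: Knoevenagel condensation of the open aldehyde form (the ketone does not condense under these conditions) followed by reversible 5-exo oxa-Michael addition of the tertiary alcohol, so C-3 settles under thermodynamic control with both ring substituents pseudo-equatorial, cis to the C-1 chain (estimated about 5:1, minor trans isomer removed at 9).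

Step 3
Reactants: 6 5-[(2R,4R)-5,5-dimethyl-4-(3-oxobutyl)oxolan-2-yl]-2,2-dimethyl-1,3-dioxane-4,6-dione; 7 Eschenmoser's salt (N,N-dimethylmethyleneiminium iodide)
Product: 9 methyl 2-[(2R,4R)-5,5-dimethyl-4-(3-oxobutyl)oxolan-2-yl]prop-2-enoate, via Mannich base 8 (not isolated)
Conditions: 7 (1.3 equiv), MeOH, rt → 65 °C, 16 h
Reagents that add atoms: methanol, CO
Why: Mannich reaction at the acidic Meldrum's carbon, then methanolysis, loss of acetone and CO2 and β-elimination of dimethylamine (decarboxylative Mannich methylenation) give the α-substituted acrylate without strong base, so the methyl ketone and C-3 are not touched.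

Step 4
Reactants: 9 methyl 2-[(2R,4R)-5,5-dimethyl-4-(3-oxobutyl)oxolan-2-yl]prop-2-enoate; 10 iodoacetaldehyde diethyl acetal (1,1-diethoxy-2-iodoethane)
Product: 11 methyl (2S)-5,5-diethoxy-2-[(2R,4R)-5,5-dimethyl-4-(3-oxobutyl)oxolan-2-yl]pentanoate
Conditions: 10 (3 equiv), (Me3Si)3SiH (2 equiv), MgBr2·OEt2 (3 equiv), thioxanthen-9-one (2 mol %), CH2Cl2 (0.05 M), 405 nm LEDs, −78 °C
Reagents that add atoms: none
Why: Proposed new method: a visible-light-started silyl-radical chain in which triplet thioxanthone abstracts the Si–H hydrogen, (Me3Si)3Si• takes iodine from 10, the 2,2-diethoxyethyl radical adds to C-5 of the Mg-activated acrylate (Giese addition), and the resulting α-ester radical, held in a six-membered chelate between MgBr2, the ester carbonyl and the oxolane oxygen, takes hydrogen from the bulky silane on the face anti to the ring CH2, which sets C-4 as in the target; the closest known chemistry is the tin-hydride reduction of α-halo-β-alkoxy esters under MgBr2·OEt2 chelation control (Guindon-type) and silane-mediated Giese additions.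

Step 5
Reactants: 12 1-methyl-1H-tetrazole-5-thiol; 13 1-bromo-3-chloropropane
Product: 14 5-[(3-chloropropyl)sulfanyl]-1-methyl-1H-tetrazole
Conditions: K2CO3, acetone, rt
Reagents that add atoms: none
Why: SN2 S-alkylation of the thiolate at the more reactive C–Br end.

Step 6
Reactants: 15 diethyl {2-[methoxy(methyl)amino]-2-oxoethyl}phosphonate; 14 5-[(3-chloropropyl)sulfanyl]-1-methyl-1H-tetrazole
Product: 16 diethyl {1-[methoxy(methyl)amino]-5-[(1-methyl-1H-tetrazol-5-yl)sulfanyl]-1-oxopentan-2-yl}phosphonate (racemic)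
Conditions: 15 (1.5 equiv), NaH (1.0 equiv), NaI (0.2 equiv), DMF, 0 → 60 °C
Reagents that add atoms: none
Why: SN2 alkylation of the sodium phosphonoacetamide anion with in situ Finkelstein activation; the sulfide is carried through this step because it has no acidic α-hydrogen, and the new C-8 centre is destroyed later.

Step 7
Reactants: 16 diethyl {1-[methoxy(methyl)amino]-5-[(1-methyl-1H-tetrazol-5-yl)sulfanyl]-1-oxopentan-2-yl}phosphonate
Product: 17 diethyl {1-[methoxy(methyl)amino]-5-[(1-methyl-1H-tetrazol-5-yl)sulfonyl]-1-oxopentan-2-yl}phosphonate (racemic)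
Conditions: 30% H2O2 (5 equiv), (NH4)6Mo7O24·4H2O (10 mol %), EtOH, 0 °C → rt
Reagents that add atoms: hydrogen peroxide, OO
Why: Molybdate-catalysed sulfide-to-sulfone oxidation, to which phosphonate and Weinreb amide are inert.

Step 8
Reactants: 11 methyl (2S)-5,5-diethoxy-2-[(2R,4R)-5,5-dimethyl-4-(3-oxobutyl)oxolan-2-yl]pentanoate; 17 diethyl {1-[methoxy(methyl)amino]-5-[(1-methyl-1H-tetrazol-5-yl)sulfonyl]-1-oxopentan-2-yl}phosphonate
Product: 18 methyl (2S)-2-[(2R,4R)-4-[(3Z)-7-(diethoxyphosphoryl)-8-[methoxy(methyl)amino]-3-methyl-8-oxooct-3-en-1-yl]-5,5-dimethyloxolan-2-yl]-5,5-diethoxypentanoate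
Conditions: 17 (1.5 equiv), LiN(SiMe3)2 (3.1 equiv), THF, −78 °C, 20 min; then 11, −78 → −20 °C; aq. NH4Cl
Reagents that add atoms: none
Why: Julia–Kocienski olefination, in which 1-methyltetrazolyl sulfone anions add to methyl ketones and collapse stereospecifically (Smiles rearrangement, loss of SO2) to the Z-trisubstituted alkene with the larger ketone substituent cis to the new chain, while the phosphonate site rides along as its unreactive lithium salt.

Step 9
Reactants: 18 methyl (2S)-2-[(2R,4R)-4-[(3Z)-7-(diethoxyphosphoryl)-8-[methoxy(methyl)amino]-3-methyl-8-oxooct-3-en-1-yl]-5,5-dimethyloxolan-2-yl]-5,5-diethoxypentanoate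
Product: 19 methyl (2S)-2-[(2R,4R)-4-[(3Z)-7-(diethoxyphosphoryl)-8-[methoxy(methyl)amino]-3-methyl-8-oxooct-3-en-1-yl]-5,5-dimethyloxolan-2-yl]-5-oxopentanoate
Conditions: AcOH/THF/H2O (3:1:1), 45 °C
Reagents that add atoms: water, O
Why: Mild acid-catalysed acetal hydrolysis that leaves the trisubstituted alkene, the esters and the C-4 stereocentre alone.

Step 10
Reactants: 19 methyl (2S)-2-[(2R,4R)-4-[(3Z)-7-(diethoxyphosphoryl)-8-[methoxy(methyl)amino]-3-methyl-8-oxooct-3-en-1-yl]-5,5-dimethyloxolan-2-yl]-5-oxopentanoate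
Product: 20 methyl (1R,4Z,8E,12S,13R)-8-[methoxy(methyl)carbamoyl]-4,15,15-trimethyl-14-oxabicyclo[11.2.1]hexadeca-4,8-diene-12-carboxylate
Conditions: LiCl (10 equiv), DBU (5 equiv), MeCN, 1 mM (syringe-pump addition), 25 → 50 °C
Reagents that add atoms: none
Why: Intramolecular Horner–Wadsworth–Emmons reaction under Masamune–Roush conditions closes the 14-membered ring at C-7=C-8, and α-substituted phosphonates give the E enamide (carbonyl trans to C-6, ring carbons cis) under bases too weak to epimerise C-4.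

Step 11
Reactants: 20 methyl (1R,4Z,8E,12S,13R)-8-[methoxy(methyl)carbamoyl]-4,15,15-trimethyl-14-oxabicyclo[11.2.1]hexadeca-4,8-diene-12-carboxylate
Product: 21 (1R,4Z,8E,12R,13R)-12-(hydroxymethyl)-4,15,15-trimethyl-14-oxabicyclo[11.2.1]hexadeca-4,8-diene-8-carbaldehyde
Conditions: i-Bu2AlH (4.5 equiv), CH2Cl2, −78 → 0 °C; aq. potassium sodium tartrate
Reagents that add atoms: none
Why: Hydride reduction in which the Weinreb amide stops at the chelated hemiaminal and gives the enal on work-up (Weinreb reduction) while the saturated methyl ester goes to the primary alcohol.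

Step 12
Reactants: 21 (1R,4Z,8E,12R,13R)-12-(hydroxymethyl)-4,15,15-trimethyl-14-oxabicyclo[11.2.1]hexadeca-4,8-diene-8-carbaldehyde; 4 Meldrum's acid (2,2-dimethyl-1,3-dioxane-4,6-dione)
Product: 22 3-{[(1R,4Z,8E,12R,13R)-8-formyl-4,15,15-trimethyl-14-oxabicyclo[11.2.1]hexadeca-4,8-dien-12-yl]methoxy}-3-oxopropanoic acid (CNP0170412.1)
Conditions: 4 (1.3 equiv), toluene, 85 °C, 4 h
Reagents that add atoms: none
Why: Acylative ring-opening of Meldrum's acid by the primary alcohol with loss of acetone gives the malonic half-ester directly, and without an amine catalyst Knoevenagel condensation at the hindered α-branched enal should be slower.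

## Compound list

1 | (R)-(+)-α-terpineol, 2-[(1R)-4-methylcyclohex-3-en-1-yl]propan-2-ol | CC1=CC[C@@H](CC1)C(C)(C)O | starting material
2 | (3R)-3-(2-hydroxypropan-2-yl)-6-oxoheptanal | CC(=O)CC[C@H](CC=O)C(C)(C)O | intermediate
3 | (4R)-5,5-dimethyl-4-(3-oxobutyl)oxolan-2-ol | CC(=O)CC[C@@H]1CC(O)OC1(C)C | intermediate
4 | Meldrum's acid, 2,2-dimethyl-1,3-dioxane-4,6-dione | CC1(C)OC(=O)CC(=O)O1 | starting material
5 | 5-[(3R)-4-hydroxy-4-methyl-3-(3-oxobutyl)pentylidene]-2,2-dimethyl-1,3-dioxane-4,6-dione | CC(=O)CC[C@H](CC=C1C(=O)OC(C)(C)OC1=O)C(C)(C)O | intermediate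
6 | 5-[(2R,4R)-5,5-dimethyl-4-(3-oxobutyl)oxolan-2-yl]-2,2-dimethyl-1,3-dioxane-4,6-dione | CC(=O)CC[C@@H]1C[C@@H](OC1(C)C)C2C(=O)OC(C)(C)OC2=O | intermediate
7 | Eschenmoser's salt, N,N-dimethylmethyleneiminium iodide | C=[N+](C)C.[I-] | starting material
8 | 5-[(dimethylamino)methyl]-5-[(2R,4R)-5,5-dimethyl-4-(3-oxobutyl)oxolan-2-yl]-2,2-dimethyl-1,3-dioxane-4,6-dione | CC(=O)CC[C@@H]1C[C@@H](OC1(C)C)C2(CN(C)C)C(=O)OC(C)(C)OC2=O | intermediate
9 | methyl 2-[(2R,4R)-5,5-dimethyl-4-(3-oxobutyl)oxolan-2-yl]prop-2-enoate | CC(=O)CC[C@@H]1C[C@@H](OC1(C)C)C(=C)C(=O)OC | intermediate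
10 | iodoacetaldehyde diethyl acetal, 1,1-diethoxy-2-iodoethane | CCOC(CI)OCC | starting material
11 | methyl (2S)-5,5-diethoxy-2-[(2R,4R)-5,5-dimethyl-4-(3-oxobutyl)oxolan-2-yl]pentanoate | CC(=O)CC[C@@H]1C[C@@H](OC1(C)C)[C@H](CCC(OCC)OCC)C(=O)OC | intermediate
12 | 1-methyl-1H-tetrazole-5-thiol | Cn1nnnc1S | starting material
13 | 1-bromo-3-chloropropane | ClCCCBr | starting material
14 | 5-[(3-chloropropyl)sulfanyl]-1-methyl-1H-tetrazole | Cn1nnnc1SCCCCl | intermediate
15 | diethyl {2-[methoxy(methyl)amino]-2-oxoethyl}phosphonate | CCOP(=O)(OCC)CC(=O)N(C)OC | starting material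
16 | diethyl {1-[methoxy(methyl)amino]-5-[(1-methyl-1H-tetrazol-5-yl)sulfanyl]-1-oxopentan-2-yl}phosphonate (racemic) | CCOP(=O)(OCC)C(CCCSc1nnnn1C)C(=O)N(C)OC | intermediate
17 | diethyl {1-[methoxy(methyl)amino]-5-[(1-methyl-1H-tetrazol-5-yl)sulfonyl]-1-oxopentan-2-yl}phosphonate (racemic) | CCOP(=O)(OCC)C(CCCS(=O)(=O)c1nnnn1C)C(=O)N(C)OC | intermediate
18 | methyl (2S)-2-[(2R,4R)-4-[(3Z)-7-(diethoxyphosphoryl)-8-[methoxy(methyl)amino]-3-methyl-8-oxooct-3-en-1-yl]-5,5-dimethyloxolan-2-yl]-5,5-diethoxypentanoate (both epimers at the phosphonate carbon) | C/C(CC[C@@H]1C[C@@H](OC1(C)C)[C@H](CCC(OCC)OCC)C(=O)OC)=C/CCC(P(=O)(OCC)OCC)C(=O)N(C)OC | intermediate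
19 | methyl (2S)-2-[(2R,4R)-4-[(3Z)-7-(diethoxyphosphoryl)-8-[methoxy(methyl)amino]-3-methyl-8-oxooct-3-en-1-yl]-5,5-dimethyloxolan-2-yl]-5-oxopentanoate | C/C(CC[C@@H]1C[C@@H](OC1(C)C)[C@H](CCC=O)C(=O)OC)=C/CCC(P(=O)(OCC)OCC)C(=O)N(C)OC | intermediate
20 | methyl (1R,4Z,8E,12S,13R)-8-[methoxy(methyl)carbamoyl]-4,15,15-trimethyl-14-oxabicyclo[11.2.1]hexadeca-4,8-diene-12-carboxylate | C/C1=C/CC/C(C(=O)N(C)OC)=C\CC[C@H](C(=O)OC)[C@H]2C[C@@H](CC1)C(C)(C)O2 | intermediate
21 | (1R,4Z,8E,12R,13R)-12-(hydroxymethyl)-4,15,15-trimethyl-14-oxabicyclo[11.2.1]hexadeca-4,8-diene-8-carbaldehyde | C/C1=C/CC/C(C=O)=C\CC[C@H](CO)[C@H]2C[C@@H](CC1)C(C)(C)O2 | intermediate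
22 | 3-{[(1R,4Z,8E,12R,13R)-8-formyl-4,15,15-trimethyl-14-oxabicyclo[11.2.1]hexadeca-4,8-dien-12-yl]methoxy}-3-oxopropanoic acid | C/C1=C/CC/C(C=O)=C\CC[C@H](COC(=O)CC(=O)O)[C@H]2C[C@@H](CC1)C(C)(C)O2 | target

## Step count and risks

Total steps: 12. Longest linear sequence: 9 (steps 1–4 and 8–12, from 1).

Step 4 (the new light-driven chelate-controlled addition / hydrogen transfer). The gem-dimethyl-flanked ring oxygen may chelate Mg poorly, which would erode or invert the C-4 selectivity, and the silyl radical may add to the acrylate. The fallback uses known chemistry only and separates C–C bond formation from the hydrogen transfer. It sets out from 6. C-alkylation with 3-bromo-1,1-diethoxypropane (K2CO3, NaI, DMF, 50 °C) gives 5-(3,3-diethoxypropyl)-5-[(2R,4R)-5,5-dimethyl-4-(3-oxobutyl)oxolan-2-yl]-2,2-dimethyl-1,3-dioxane-4,6-dione F1. Refluxing methanol opens it, with loss of acetone, to 5,5-diethoxy-2-(methoxycarbonyl)-2-[(2R,4R)-5,5-dimethyl-4-(3-oxobutyl)oxolan-2-yl]pentanoic acid F2. DCC and N-hydroxypyridine-2-thione convert the acid into the Barton ester 1-methyl 3-(2-sulfanylidenepyridin-1(2H)-yl) 2-(3,3-diethoxypropyl)-2-[(2R,4R)-5,5-dimethyl-4-(3-oxobutyl)oxolan-2-yl]propanedioate F3. Barton reductive decarboxylation with Bu3SnH and MgBr2·OEt2 (CH2Cl2, −78 °C, Et3B/air) produces the same chelated C-4 radical and reduces it by the documented chelation-controlled tin hydride transfer, coming back to the route at 11.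

Step 8 (dianion of 17, enolisable methyl ketone, Z/E ratio with a ketone whose two alkyl groups differ little). The fallback changes which olefination closes the ring. It sets out from 11. Acetal hydrolysis (AcOH/THF/H2O) gives methyl (2S)-2-[(2R,4R)-5,5-dimethyl-4-(3-oxobutyl)oxolan-2-yl]-5-oxopentanoate F4. Aldehyde-selective HWE with the sulfide phosphonate 16 (LiCl, DBU, MeCN) gives methyl (2S,5E)-2-[(2R,4R)-5,5-dimethyl-4-(3-oxobutyl)oxolan-2-yl]-6-[methoxy(methyl)carbamoyl]-9-[(1-methyl-1H-tetrazol-5-yl)sulfanyl]non-5-enoate F5. Oxidation with H2O2 and (NH4)6Mo7O24·4H2O gives methyl (2S,5E)-2-[(2R,4R)-5,5-dimethyl-4-(3-oxobutyl)oxolan-2-yl]-6-[methoxy(methyl)carbamoyl]-9-[(1-methyl-1H-tetrazol-5-yl)sulfonyl]non-5-enoate F6. A ring-closing Julia–Kocienski olefination onto the methyl ketone (LiN(SiMe3)2, THF, 1 mM, −78 °C → rt) then has only one acidic site to address, and the bridged 14-membered ring should favour the ring-cis (Z) alkene. It comes back to the route at 20.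

Step 10 (closure of the 14-membered ring with a hindered α-substituted phosphonate; oligomerisation or slow reaction). The fallback is ring-closing metathesis and sets out from 19. Takai–Lombardo methylenation of the aldehyde (Zn, CH2Br2, TiCl4, THF) gives methyl (2S)-2-[(2R,4R)-4-[(3Z)-7-(diethoxyphosphoryl)-8-[methoxy(methyl)amino]-3-methyl-8-oxooct-3-en-1-yl]-5,5-dimethyloxolan-2-yl]hex-5-enoate F7. HWE with aqueous formaldehyde (K2CO3, THF/H2O) gives methyl (2S)-2-[(2R,4R)-4-[(3Z)-7-[methoxy(methyl)carbamoyl]-3-methylocta-3,7-dien-1-yl]-5,5-dimethyloxolan-2-yl]hex-5-enoate F8. Ring-closing metathesis (second-generation Hoveyda–Grubbs catalyst, toluene, 80 °C, 1 mM) forms the trisubstituted E enamide and comes back to the route at 20.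

## Further compounds

F1 | step 4 | 5-(3,3-diethoxypropyl)-5-[(2R,4R)-5,5-dimethyl-4-(3-oxobutyl)oxolan-2-yl]-2,2-dimethyl-1,3-dioxane-4,6-dione | CC(=O)CC[C@@H]1C[C@@H](OC1(C)C)C2(CCC(OCC)OCC)C(=O)OC(C)(C)OC2=O
F2 | step 4 | 5,5-diethoxy-2-(methoxycarbonyl)-2-[(2R,4R)-5,5-dimethyl-4-(3-oxobutyl)oxolan-2-yl]pentanoic acid | CC(=O)CC[C@@H]1C[C@@H](OC1(C)C)C(CCC(OCC)OCC)(C(=O)OC)C(=O)O
F3 | step 4 | 1-methyl 3-(2-sulfanylidenepyridin-1(2H)-yl) 2-(3,3-diethoxypropyl)-2-[(2R,4R)-5,5-dimethyl-4-(3-oxobutyl)oxolan-2-yl]propanedioate | CC(=O)CC[C@@H]1C[C@@H](OC1(C)C)C(CCC(OCC)OCC)(C(=O)OC)C(=O)ON2C=CC=CC2=S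
F4 | step 8 | methyl (2S)-2-[(2R,4R)-5,5-dimethyl-4-(3-oxobutyl)oxolan-2-yl]-5-oxopentanoate | CC(=O)CC[C@@H]1C[C@@H](OC1(C)C)[C@H](CCC=O)C(=O)OC
F5 | step 8 | methyl (2S,5E)-2-[(2R,4R)-5,5-dimethyl-4-(3-oxobutyl)oxolan-2-yl]-6-[methoxy(methyl)carbamoyl]-9-[(1-methyl-1H-tetrazol-5-yl)sulfanyl]non-5-enoate | CC(=O)CC[C@@H]1C[C@@H](OC1(C)C)[C@H](CC/C=C(\CCCSc2nnnn2C)C(=O)N(C)OC)C(=O)OC
F6 | step 8 | methyl (2S,5E)-2-[(2R,4R)-5,5-dimethyl-4-(3-oxobutyl)oxolan-2-yl]-6-[methoxy(methyl)carbamoyl]-9-[(1-methyl-1H-tetrazol-5-yl)sulfonyl]non-5-enoate | CC(=O)CC[C@@H]1C[C@@H](OC1(C)C)[C@H](CC/C=C(\CCCS(=O)(=O)c2nnnn2C)C(=O)N(C)OC)C(=O)OC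
F7 | step 10 | methyl (2S)-2-[(2R,4R)-4-[(3Z)-7-(diethoxyphosphoryl)-8-[methoxy(methyl)amino]-3-methyl-8-oxooct-3-en-1-yl]-5,5-dimethyloxolan-2-yl]hex-5-enoate | C/C(CC[C@@H]1C[C@@H](OC1(C)C)[C@H](CCC=C)C(=O)OC)=C/CCC(P(=O)(OCC)OCC)C(=O)N(C)OC
F8 | step 10 | methyl (2S)-2-[(2R,4R)-4-[(3Z)-7-[methoxy(methyl)carbamoyl]-3-methylocta-3,7-dien-1-yl]-5,5-dimethyloxolan-2-yl]hex-5-enoate | C/C(CC[C@@H]1C[C@@H](OC1(C)C)[C@H](CCC=C)C(=O)OC)=C/CCC(=C)C(=O)N(C)OC
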